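Of the 5 questions here, 4 ask for L at the end of a flask and one asks which flask holds most.

| flask | Q | G | temperature | remark | time |
|---|---|---|---|---|---|
| south-east | 20 mM | 5 mM | 70 °C | run made earlier |  |
| north-west | 20 mM | 20 mM | 100 °C | run made earlier |  |
| blue | 20 mM | 10.0 mM | 75 °C |  | 10 h |
| teal | 20 mM | 10.0 mM | 125 °C |  | 10 h |
| red | 20 mM | 10.0 mM |  | at 75 °C until 8.0 h, from then on at 125 °C | 10 h |
| green | 20 mM | 10.0 mM | 100 °C |  | 10 h |

- south-east (time / h: L / %, Q / %): 0.667: 2, 100; 2.00: 0, 100; 4.00: 1, 96; 6.00: 3, 98; 8.00: 2, 98
- north-west (time / h: L / %, Q / %): 0.200: 4, 94; 0.667: 9, 92; 1.33: 18, 82; 2.00: 22, 77; 2.50: 24, 71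

(standard deviation of a reading: 1.5 percentage points)

- the flask that comes out highest in amount of L, in percent of the Q charged, or "all alike" when all lie within 1.5 percentage points (blue / teal / red / green / all alike)
- L at the end, in percent of the Q charged, blue
- L at the end, in percent of the Q charged, teal
- L at the end, in percent of the Q charged, red
- L at the end, in percent of the Q charged, green

- what was read earlier has a scatter of 1.5 percentage points, one standard deviation

I ask first which given number must be known well. The south-east rate is poorly held, since its last L of 2% lies close to the scatter of 1.5 percentage points, but an error there, like a change of temperature or time, alters how fast G goes and not how much L a G can give. The count of L per G is different, because the ceiling I reckon below scales with it, so that count is the number I must hold. In the north-west run at 2.50 h, Q has lost 29.0% and L stands at 24%, a gap of 5 points against a scatter of 2.1 points for such a difference, so I suspect a side route of Q, but neither run reads G, so one G per L stays my assumption.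

G is then the limiting reagent, as 10.0 mM is less than 20 mM. My quantity is the G ceiling, [G]/[Q] at charge, the most L the charge can form at one G per L, here 50.0% of the Q charged. The ceiling times the share of G spent is a tally of L ever formed, and L standing can lie below that tally. Blue, teal, red and green share this charge, so I commit to L under 50.0% in each.

The forecast names teal as highest, with blue 9%, teal 47%, red 36% and green 33%, on the ground that “The Q loss roughly matches the L formed”.

The flasks give blue 9.98%, teal 6.90%, red 22.0% and green 26.8%, so green holds most.

    Q + G → L (k = 7.50 M⁻¹ h⁻¹, Ea = 79.0 kJ mol⁻¹)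
    L → E (k = 0.0140 h⁻¹, Ea = 121 kJ mol⁻¹)
    Q → D (k = 0.00220 h⁻¹, Ea = 122 kJ mol⁻¹)
    Q + L → Z (k = 1.70 M⁻¹ h⁻¹, Ea = 102 kJ mol⁻¹)
    (constants at 100 °C)

In this scheme each L formed takes one G, so the tally holds. Teal keeps 4.28% of its G at 10.0 h, which tallies 47.9%, yet L stands at 6.90%, while green tallies 33.9% and holds 26.8%. The neighbour of green charged with 80 mM of Q has 0.125 equiv of G, a ceiling of 12.5%. It keeps 0.605% of its G, which tallies 12.4%, and it ends with L at 4.47%.

The numbers in the tables are calculated from invented constants; noise was put on by code.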